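(Readings and results were computed for substances that don't exist, noise included.)

Percent of the two substrates charged together is the unit to watch. On it, the zero of the scale is a catalyst without preference: both substrates stay level and the product ratio stands at 1.

the same everywhere: left-handed substrate 0.50 M; right-handed substrate 0.50 M

| charge | protic impurity | solid reagent | catalyst | remark | time |
|---|---|---|---|---|---|
| eta | 0.050 M | 3 equiv | 20 mol% | the very flask that is asked about, followed so far |  |
| theta | 0.050 M | 3 equiv | 40 mol% | run made earlier |  |
| flask | 0.0500 M | 3.00 equiv | 20 mol% |  | 2.5 min |

| run | time / s | right-handed substrate / % | right-handed product / % | left-handed substrate / % | left-handed product / % |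
|---|---|---|---|---|---|
| eta | 10.0 | 50.8 | 0 | 50.0 | 0.4 |
| eta | 12.0 | 50.5 | 0.7 | 50.4 | 0 |
| eta | 20.0 | 49.8 | 0.2 | 49.3 | 0.1 |
| eta | 30.0 | 49.7 | 0.7 | 49.5 | 1.3 |
| eta | 50.0 | 49.5 | 0.7 | 48.3 | 2.0 |
| theta | 10.0 | 51.0 | 0.5 | 49.8 | 0.1 |
| theta | 15.0 | 49.3 | 0 | 48.9 | 0.5 |
| theta | 30.0 | 49.8 | 0 | 48.2 | 1.5 |
| theta | 50.0 | 49.5 | 1.5 | 45.5 | 4.3 |
| theta | 60.0 | 49.7 | 0.5 | 44.8 | 4.9 |
| theta | 80.0 | 49.7 | 1.1 | 43.4 | 6.8 |
| theta | 120 | 47.0 | 1.4 | 39.6 | 11.5 |

(readings scatter by 0.5 percentage points)

- catalyst is single-handed; left-handed substrate and right-handed substrate are mirror images of each other, charged as a racemate, each of them at the stated concentration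
- given per volume of solution although it is solid: solid reagent
- the numbers in the tables scatter with a standard deviation of 0.5 percentage points
- at the start none of the solid reagent is in solution

* the species that holds most of what was charged as left-handed substrate and right-handed substrate together, at 2.5 min (right-handed substrate / right-handed product / left-handed product / left-handed substrate)
* the largest share itself, whichever of these holds it, in percent of the left-handed substrate and right-handed substrate together charged

Which figure carries eta? Summed left-handed product over summed right-handed product in theta, from 50.0 s on, gives 6.11. This is the product ratio, at low conversion close to the selectivity factor. A delay that holds up both products alike cancels from it.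

Where is it weak? The right-handed product readings lie near the scatter of 0.5 percentage points, and theta's last reading alone gives 8.21, so a pooled reading is the safer one.

How much left-handed product will eta hold at 2.5 min? At 50.0 s, theta, with twice the catalyst, holds twice eta's product. So I take half of theta's late slope and extend from eta's 2.0%, which gives 7.14%.

And the share? Each product comes out of its own substrate, so dividing by the ratio gives 1.17% right-handed product. My reckoning then leaves 42.9% left-handed substrate in eta and 48.8% right-handed substrate, so eta holds more right-handed substrate than left-handed substrate.

And if the ratio is off? With theta's last reading, the share reads 49.1%. The order stands in that case too: the gap between the substrates in my reckoning is 6 points.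

The forecast puts right-handed substrate first at 49.3%, above my figure, on the ground: “The right-handed substrate reacts roughly ten times slower”.

The flask gives right-handed substrate at 48.7%, on this scheme:

    partner + catalyst + left-handed substrate → catalyst + left-handed product (k = 0.190 M⁻² s⁻¹)
    partner + catalyst + right-handed substrate → catalyst + right-handed product (k = 0.0280 M⁻² s⁻¹)
    partner + protic impurity → quenched reagent (k = 0.300 M⁻¹ s⁻¹)
    partner → decomposed reagent (k = 0.0440 s⁻¹)
    solid reagent ⇌ partner, rate k5*(cs5 - [partner]) while solid is left; crystals form when [partner] > cs5 (solubility = 0.230 M, k = 0.0240 s⁻¹)

Beside it stand 42.1% left-handed substrate, 7.94% left-handed product and 1.26% right-handed product, a product ratio of 6.30 in this flask. Now take the neighbour flask with c(protic impurity) at 0.020 M, which holds 8.22% left-handed product at 2.50 min. Dividing that by 6.11 gives 1.35% right-handed product, and the neighbour flask holds 1.31%.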